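## Analysis of the target

The target is the 7-O-geranyl ether of a (2R,3R)-3-hydroxyflavanone: a chroman-4-one whose benzo ring A carries the geranyloxy group at C7, whose pyranone ring C carries a hydroxyl at C3, and whose C2 carries the catechol ring B. The only stereocentres are C2 (R) and C3 (R); they are adjacent and trans, with aryl and hydroxyl both equatorial on the half-chair of ring C. Three motifs are sensitive. The free catechol oxidises readily, above all as a phenoxide. The geranyl aryl ether, with two trisubstituted alkenes, rules out hydrogenolysis, peracids and strong protic acid. The alpha-hydroxy ketone with an aryloxy group at the beta carbon opens under base (retro-oxa-Michael, helped by the 4'-hydroxyl), which scrambles C2 and C3, and it can be dehydrogenated to the flavonol. The difficulty is therefore to set both centres in the absolute sense while ring C is formed, and to bring C4 to the ketone level and remove the protecting groups without base, strong acid or alkene-reactive reagents. The strategy rests on ring C itself: the O1–C2 and C3–C4 bonds flank the two-carbon unit C2–C3 that carries ring B and oxygen. Cutting both bonds leaves O1–C8a–C4a–C4 on ring A as an oxa-diene (an ortho-quinone methide) and C2–C3 as an alkene, so ring C is the retron of a hetero-[4+2] cycloaddition.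

## Retrosynthetic reasoning

**13 to 12.** The two catechol hydroxyls are uncovered last. Silyl ethers are chosen because fluoride buffered with a weak acid removes them without generating a phenoxide next to the base-labile ring C and without touching the geranyl ether. This leads back to the bis-silyl hydroxy ketone 12.

**12 to 11.** The C4 carbonyl is traced to a C4 methine bearing a methoxy group, compound 11. That methine is a benzylic ether activated by O1 (ortho) and O7 (para), so a quinone hydride acceptor in wet solvent should take it straight to the ketone. A two-stage alternative (solvolytic exchange of methoxy for hydroxyl, then alcohol oxidation) was set aside while an acyl group sits on O3. Ionising C4 next to a 3-acyloxy group invites bridging by the ester carbonyl, and water would then deliver the acyl group to either O3 or O4. The direct oxidation never places a free hydroxyl at C4 and is one step shorter.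

**11 to 10.** The C3 hydroxyl of 11 comes from the C3 acetate of 10 by hydride cleavage of the ester. Doing this before the ketone exists means no epimerisable or base-sensitive centre is present, and the aryl silyl ethers, which would not survive basic methanolysis, are untouched.

**10 to 4 and 8 (through 9).** This is the central disconnection: O1–C2 and C3–C4 are cut together. It is made here because it removes ring C and both stereocentres in one operation and leaves two achiral, configurationally stable partners of similar size. Ring A becomes the salicylaldehyde dimethyl acetal 4, which under acid loses one methoxy group to give the methoxy-substituted ortho-quinone methide 9. The C2–C3 unit becomes the (E)-enol acetate 8 of the ring B arylacetaldehyde. The forward reaction has three tasks: join the acetoxy-bearing carbon to the methide carbon and the aryl-bearing carbon to the phenol oxygen, not the reverse; carry the alkene geometry into the 2,3-trans relation; and discriminate the enantiofaces, for which a chiral binaphthol-derived phosphoric acid is used. The acetal delivers C4 as a methyl ether, one oxidation level below the ketone. The acetoxy group is chosen over an alkoxy or silyloxy group because it is a weak donor: the para-silyloxy aryl group then decides the polarity of the alkene.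

**8 to 7, 6 and 5.** The enol acetate must be a single (E) isomer, and enol acetylation of an arylacetaldehyde would not guarantee that. The C–O bond is therefore cut to give the (E)-alkenylboronate 7, whose copper-mediated coupling with acetate is stereoretentive. Compound 7 is cut at the C=C bond to the bis-silylated aldehyde 6 (one-step trans-selective boron–Wittig olefination), and 6 comes from 3,4-dihydroxybenzaldehyde 5. This avoids an alkyne and a separate hydroboration.

**4 to 3, 1 and 2.** The acetal 4 comes from the salicylaldehyde 3, and 3 from 2,4-dihydroxybenzaldehyde 1 and geranyl bromide 2 by selective alkylation of the 4-hydroxyl; the 2-hydroxyl is held in a hydrogen bond to the aldehyde. Installing the geranyl group first means no late phenol differentiation is needed.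

## Alternatives that were turned down

**Alternative 1:** Ring A is carried as a cyclohexenone and C4–C4a and O1–C2 are cut. The kinetic enolate of the geranyl vinylogous ester A2 would be acylated at the future C4a by the trans-glycidic ester A3. The enol oxygen of the resulting 1,3-diketone would then open the epoxide at the benzylic carbon with inversion (6-endo), giving the tetrahydrochromenone A1.
- For: both stereocentres would come from an epoxide that can be made enantiopure before the fragments are joined; C4 is born as the ketone; O3 needs no protecting group. On the source of absolute configuration it is more predictable than an untested catalytic cycloaddition.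
- Against: acylating a ketone enolate with an ester gives a more acidic diketone, which consumes base and exposes the epoxide to enolate chemistry. The 6-endo opening competes with 5-exo attack at the other epoxide carbon, and the para-silyloxy aryl group that favours endo opening also favours ionisation and loss of configuration at C2. Most seriously, A1 still lacks the aromatic ring A. Removing two hydrogens from C5/C6 needs an oxidant in a molecule that holds an allylic enol ether, a free carbinol next to a ketone and a benzylic C2–H, where dehydrogenation across C2–C3 is the easier reaction.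
- Comparison: similar in length; the chosen route has ring A aromatic from the first step and needs only one mild benzylic oxidation.

**Alternative 2:** Only C4–C4a is cut. The bromo amide A5 already contains the O1–C2 aryl ether and both stereocentres. Halogen–lithium exchange at the future C4a would give an aryllithium that attacks the N-methoxy-N-methylamide and closes ring C to the tris-silyl chromanone A4.
- For: every step is of an established type; the ketone appears at the correct oxidation level; the stereocentres can be set by an asymmetric dihydroxylation of a cinnamate. On predictability it is the strongest of the four.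
- Against: A5 needs a long linear sequence (dihydroxylation, differentiation of the two hydroxyls, aryl ether formation, amide formation, silylation). The aryl ether must be formed with clean inversion at a benzylic carbon bearing a para-silyloxy aryl group, a centre that ionises easily, using a hindered ortho-bromophenol. In the exchange step the acidic proton alpha to the amide and the aryloxy leaving group at the beta carbon invite elimination, and the allylic geranyl ether is exposed to an alkyllithium.
- Comparison: more certain step by step, but several steps longer and with its own configurational risk at C2. The chosen route offers convergence and forms ring C and both centres in one catalytic step.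

**Alternative 3:** C3–C4 is cut. A chiral triazolylidene carbene would convert the ring A aldehyde of the dialdehyde A7 into an acyl anion equivalent that adds to the side-chain aldehyde, giving the hydroxy ketone A6, which is the same compound as 12 of the chosen route.
- For: on paper the shortest route; it delivers the C4 ketone and the free C3 hydroxyl directly and would save the two redox steps after ring closure. On step count and oxidation state it is better than the chosen route.
- Against: the future C2 in A7 is alpha to an aldehyde, benzylic and oxygen-substituted, so it cannot hold its configuration. Both centres would have to be set by dynamic kinetic resolution during cyclisation, with no structural element securing trans over cis. The carbene must also pick the electron-rich, ortho-substituted aromatic aldehyde (deactivated by the para geranyloxy group) over the more electrophilic aliphatic aldehyde; the wrong choice, or isomerisation through the ene-diol, gives the 4-hydroxy-3-ketone. Assembling A7 from an alpha-functionalised arylacetaldehyde is itself awkward.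
- Comparison: the chosen route uses achiral, stable partners and ties the relative configuration to an alkene geometry that is fixed before the key step.

Key step: step 6

Assumption: which antipode of the binaphthyl phosphoric acid gives the (2R,3S) cycloadduct cannot be deduced with confidence; that antipode is identified in a first screen, and the route is written for it.

## Route

Step 1
Reactants: 1 resorcylaldehyde (2,4-dihydroxybenzaldehyde); 2 geranyl bromide ((2E)-1-bromo-3,7-dimethylocta-2,6-diene)
Product: 3 salicylaldehyde geranyl ether 4-{[(2E)-3,7-dimethylocta-2,6-dien-1-yl]oxy}-2-hydroxybenzaldehyde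
Conditions: K2CO3 (1.05 equiv), acetone, 40 °C
Reagents that add atoms: none
Why: Williamson ether synthesis; the 2-hydroxyl is hydrogen-bonded to the aldehyde and much less nucleophilic, so one equivalent of mild base should alkylate O4 only, and the primary allylic bromide reacts by direct SN2 displacement without allylic transposition.

Step 2
Reactants: 3 salicylaldehyde geranyl ether
Product: 4 dimethyl acetal 2-(dimethoxymethyl)-5-{[(2E)-3,7-dimethylocta-2,6-dien-1-yl]oxy}phenol
Conditions: HC(OMe)3 (5 equiv), MeOH, pyridinium p-toluenesulfonate (5 mol%), 40 °C; then Et3N, concentrate, filter through basic alumina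
Reagents that add atoms: trimethyl orthoformate, COC(OC)OC; methanol, CO
Why: acid-catalysed acetalisation driven by the orthoformate as water scavenger; the weak pyridinium acid should leave the allylic aryl ether intact, and a basic quench keeps the labile acetal from reverting.

Step 3
Reactants: 5 protocatechualdehyde (3,4-dihydroxybenzaldehyde)
Product: 6 bis-silyl aldehyde 3,4-bis(tert-butyldimethylsilyloxy)benzaldehyde
Conditions: TBSCl (2.4 equiv), imidazole (5 equiv), DMF, rt
Reagents that add atoms: tert-butyldimethylsilyl chloride, CC(C)(C)[Si](C)(C)Cl
Why: imidazole-promoted silylation of both phenols; the silyl ethers mask the catechol and keep the para oxygen a strong donor for the key step.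

Step 4
Reactants: 6 bis-silyl aldehyde
Product: 7 alkenylboronate 2-{(E)-2-[3,4-bis(tert-butyldimethylsilyloxy)phenyl]ethenyl}-4,4,5,5-tetramethyl-1,3,2-dioxaborolane
Conditions: CH2(Bpin)2 (1.2 equiv), lithium 2,2,6,6-tetramethylpiperidide (from the amine and n-BuLi, 1.2 equiv), THF, 0 °C; then 6, −78 °C to rt; H2O
Reagents that add atoms: bis(4,4,5,5-tetramethyl-1,3,2-dioxaborolan-2-yl)methane, CC1(C)OB(CB2OC(C)(C)C(C)(C)O2)OC1(C)C
Why: boron–Wittig olefination; the alpha-boryl carbanion adds to the non-enolisable aldehyde and syn elimination of the borate should give the trans alkenylboronate, while the aryl silyl ethers tolerate the hindered amide base at low temperature.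

Step 5
Reactants: 7 alkenylboronate
Product: 8 enol acetate (E)-2-[3,4-bis(tert-butyldimethylsilyloxy)phenyl]ethenyl acetate
Conditions: Cu(OAc)2 (2.0 equiv), Et3N (2.0 equiv), 4 Å MS, MeCN, dry air, rt
Reagents that add atoms: Cu(OAc)2 (acetate of divalent copper), CC(=O)[O-].CC(=O)[O-].[Cu+2]
Why: Chan–Lam-type oxidative C–O coupling of an alkenylboron compound with a carboxylate; transmetalation from boron to copper, oxidation to a trivalent copper alkenyl acetate and reductive elimination should form the C–O bond with retention of the (E) geometry.

Step 6
Reactants: 4 dimethyl acetal; 8 enol acetate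
Product: 10 (2R,3S,4R)-2-[3,4-bis(tert-butyldimethylsilyloxy)phenyl]-7-{[(2E)-3,7-dimethylocta-2,6-dien-1-yl]oxy}-4-methoxy-3,4-dihydro-2H-chromen-3-yl acetate, via methoxy ortho-quinone methide 9 (not isolated)
Conditions: 8 (1.0 equiv), 4 (1.3 equiv, slow addition), 3,3'-bis(2,4,6-triisopropylphenyl)-1,1'-binaphthyl-2,2'-diyl hydrogen phosphate (10 mol%, antipode chosen for the (2R,3S) cycloadduct), 5 Å MS, toluene, −40 °C to −20 °C
Reagents that add atoms: none
Why: Proposed new method: the phosphoric acid protonates one methoxy group of 4, methanol is taken up by the sieves, and the oxocarbenium/phenol pair collapses to methide 9, which stays hydrogen-bonded or ion-paired to the chiral phosphate through its carbonyl oxygen. The alkene of 8 attacks the methide carbon with its acetoxy-bearing carbon, because the developing positive charge is then benzylic and para to a silyloxy group, a much better arrangement than a cation next to the weakly donating, inductively withdrawing acetoxy group; the phenol oxygen then bonds to that benzylic carbon. The closest known reaction type is the chiral phosphoric acid-catalysed [4+2] cycloaddition of ortho-quinone methides with electron-rich styrenes and enol ethers to give chromans; an enol ester of an arylacetaldehyde has not served as the two-carbon partner. Ring C closes by [4+2] union of the O=C–C=C unit of 9 with the alkene (forming C3–C4 and O1–C2), either concerted and asynchronous or, if the benzylic cation has a lifetime, by 6-exo-trig capture of that quinone-methide-like cation by the phenol oxygen. C2 and C3 take their trans relation from the (E)-alkene in a suprafacial addition, and a stepwise closure also places aryl and acetoxy pseudo-equatorial, so both paths should converge on trans; their absolute configuration is set by the face of 9 left open by the 3,3'-aryl groups of the catalyst. C4 should emerge 2,4-cis from endo placement of ring B over the (E)-methide, but this centre is removed in step 8 and its epimer would be carried through unchanged. The step needs aryl at C2 and acetoxy at C3 (secured by the para-silyloxy donor), 2,3-trans geometry (secured by the alkene geometry fixed in step 5) and one enantioface (the catalyst).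

Step 7
Reactants: 10 cycloadduct acetate
Product: 11 (2R,3S,4R)-2-[3,4-bis(tert-butyldimethylsilyloxy)phenyl]-7-{[(2E)-3,7-dimethylocta-2,6-dien-1-yl]oxy}-4-methoxy-3,4-dihydro-2H-chromen-3-ol
Conditions: i-Bu2AlH (2.5 equiv), CH2Cl2, −78 °C; aq. potassium sodium tartrate
Reagents that add atoms: none
Why: reductive cleavage of the ester by hydride; at −78 °C the benzylic methyl ether, the aryl silyl ethers and the alkenes are inert, and with no carbonyl in the ring neither stereocentre can epimerise.

Step 8
Reactants: 11 hydroxy methyl ether
Product: 12 (2R,3R)-2-[3,4-bis(tert-butyldimethylsilyloxy)phenyl]-7-{[(2E)-3,7-dimethylocta-2,6-dien-1-yl]oxy}-3-hydroxy-2,3-dihydro-4H-chromen-4-one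
Conditions: DDQ (1.3 equiv), CH2Cl2/pH 7 phosphate buffer (10:1), 0 °C
Reagents that add atoms: water, O
Why: DDQ oxidation of an electron-rich benzylic ether, the reaction type used to cleave alkoxybenzyl ethers; hydride is taken from C4, which is activated by its own methoxy group and by O1 (ortho) and O7 (para), water adds to the oxocarbenium ion and the hemiketal loses methanol to give the ketone. C2 and C3 are not touched; the C3 descriptor changes from S to R only because C4 now outranks C2.

Step 9
Reactants: 12 bis-silyl hydroxy ketone
Product: 13 (2R,3R)-2-(3,4-dihydroxyphenyl)-7-{[(2E)-3,7-dimethylocta-2,6-dien-1-yl]oxy}-3-hydroxy-2,3-dihydro-4H-chromen-4-one (target)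
Conditions: Bu4NF (2.5 equiv), AcOH (3 equiv), THF, 0 °C
Reagents that add atoms: none
Why: fluoride-mediated cleavage of the aryl silyl ethers; buffering with acetic acid keeps the liberated catechol protonated, so the phenoxide-triggered opening of ring C that would scramble C2 and C3 is avoided, and the geranyl ether is inert to fluoride.

## Compound list

1 | 2,4-dihydroxybenzaldehyde | O=Cc1ccc(O)cc1O | starting material
2 | geranyl bromide, (2E)-1-bromo-3,7-dimethylocta-2,6-diene | CC(C)=CCC/C(C)=C/CBr | starting material
3 | 4-{[(2E)-3,7-dimethylocta-2,6-dien-1-yl]oxy}-2-hydroxybenzaldehyde | CC(C)=CCC/C(C)=C/COc1ccc(C=O)c(O)c1 | intermediate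
4 | 2-(dimethoxymethyl)-5-{[(2E)-3,7-dimethylocta-2,6-dien-1-yl]oxy}phenol | CC(C)=CCC/C(C)=C/COc1ccc(C(OC)OC)c(O)c1 | intermediate
5 | 3,4-dihydroxybenzaldehyde | O=Cc1ccc(O)c(O)c1 | starting material
6 | 3,4-bis(tert-butyldimethylsilyloxy)benzaldehyde | O=Cc1ccc(O[Si](C)(C)C(C)(C)C)c(O[Si](C)(C)C(C)(C)C)c1 | intermediate
7 | 2-{(E)-2-[3,4-bis(tert-butyldimethylsilyloxy)phenyl]ethenyl}-4,4,5,5-tetramethyl-1,3,2-dioxaborolane | CC1(C)OB(/C=C/c2ccc(O[Si](C)(C)C(C)(C)C)c(O[Si](C)(C)C(C)(C)C)c2)OC1(C)C | intermediate
8 | (E)-2-[3,4-bis(tert-butyldimethylsilyloxy)phenyl]ethenyl acetate | CC(=O)O/C=C/c1ccc(O[Si](C)(C)C(C)(C)C)c(O[Si](C)(C)C(C)(C)C)c1 | intermediate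
9 | (6E)-3-{[(2E)-3,7-dimethylocta-2,6-dien-1-yl]oxy}-6-(methoxymethylidene)cyclohexa-2,4-dien-1-one (methoxy ortho-quinone methide, formed in the flask and not isolated) | CC(C)=CCC/C(C)=C/COC1=CC(=O)/C(=C/OC)C=C1 | intermediate
10 | (2R,3S,4R)-2-[3,4-bis(tert-butyldimethylsilyloxy)phenyl]-7-{[(2E)-3,7-dimethylocta-2,6-dien-1-yl]oxy}-4-methoxy-3,4-dihydro-2H-chromen-3-yl acetate (2,3-trans, 2,4-cis) | CC(C)=CCC/C(C)=C/COc1ccc2c(c1)O[C@H](c1ccc(O[Si](C)(C)C(C)(C)C)c(O[Si](C)(C)C(C)(C)C)c1)[C@@H](OC(C)=O)[C@@H]2OC | intermediate
11 | (2R,3S,4R)-2-[3,4-bis(tert-butyldimethylsilyloxy)phenyl]-7-{[(2E)-3,7-dimethylocta-2,6-dien-1-yl]oxy}-4-methoxy-3,4-dihydro-2H-chromen-3-ol | CC(C)=CCC/C(C)=C/COc1ccc2c(c1)O[C@H](c1ccc(O[Si](C)(C)C(C)(C)C)c(O[Si](C)(C)C(C)(C)C)c1)[C@@H](O)[C@@H]2OC | intermediate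
12 | (2R,3R)-2-[3,4-bis(tert-butyldimethylsilyloxy)phenyl]-7-{[(2E)-3,7-dimethylocta-2,6-dien-1-yl]oxy}-3-hydroxy-2,3-dihydro-4H-chromen-4-one | CC(C)=CCC/C(C)=C/COc1ccc2c(c1)O[C@H](c1ccc(O[Si](C)(C)C(C)(C)C)c(O[Si](C)(C)C(C)(C)C)c1)[C@@H](O)C2=O | intermediate
13 | (2R,3R)-2-(3,4-dihydroxyphenyl)-7-{[(2E)-3,7-dimethylocta-2,6-dien-1-yl]oxy}-3-hydroxy-2,3-dihydro-4H-chromen-4-one | CC(C)=CCC/C(C)=C/COc1ccc2c(c1)O[C@H](c1ccc(O)c(O)c1)[C@@H](O)C2=O | target

## Step count and risk

Total steps: 9. Longest linear sequence: 7 steps (steps 3, 4, 5, 6, 7, 8 and 9, from 5); the ring A branch (steps 1 and 2) joins at step 6.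

**Step 6 (key step, proposed new method).**
- What may go wrong: the enol acetate is a weaker nucleophile than the styrenes and enol ethers known to react, so the methide may be consumed by self-condensation or by recapturing methanol before the alkene engages. Facial discrimination by the catalyst may be poor. The product may re-ionise at C4 and lose methanol. A stronger acid (the N-triflyl phosphoramide analogue) could restore reactivity but would endanger the geranyl ether.
- Fallback (known chemistry, from 6 and 4, returning at 12): the C3 oxygen is introduced after the cycloaddition, not with it. Methylenation of 6 (Ph3P=CH2 from Ph3PCH3Br and n-BuLi, THF, 0 °C) should give 3,4-bis(tert-butyldimethylsilyloxy)styrene F1, a member of the electron-rich styrene class for which the phosphoric acid-catalysed cycloaddition is established. With 4 under the conditions of step 6, using the acid of the required handedness, it should give (2S,4S)-2-[3,4-bis(tert-butyldimethylsilyloxy)phenyl]-7-(geranyloxy)-4-methoxychroman F2, which has the same spatial arrangement at C2 as 10; the descriptor differs because C3 is a methylene. DDQ in buffered wet CH2Cl2, as in step 8, should give (2S)-2-[3,4-bis(tert-butyldimethylsilyloxy)phenyl]-7-(geranyloxy)chroman-4-one F3. Hydroxylation of its potassium enolate (KN(SiMe3)2, THF, −78 °C, then 2-(phenylsulfonyl)-3-phenyloxaziridine), with the oxidant approaching anti to the C2 aryl group, should give 12. The cost is two extra steps and an enolate that can open ring C if allowed to warm.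

**Step 8.**
- What may go wrong: hydride abstraction may compete at C2–H (benzylic to the silyloxylated ring B) or at the allylic O–CH2 of the geranyl ether, and the hydroxy ketone may be over-oxidised toward the flavonol.
- Fallback (from 11, returning at 13): the C3 hydroxyl is silylated (TBSCl, imidazole, DMF, 40 °C) to give (2R,3S,4R)-2-[3,4-bis(tert-butyldimethylsilyloxy)phenyl]-3-(tert-butyldimethylsilyloxy)-7-(geranyloxy)-4-methoxychroman F4. With no participating acyl group next to C4, solvolytic exchange (pyridinium p-toluenesulfonate, acetone/H2O, rt) should give (2R,3S)-2-[3,4-bis(tert-butyldimethylsilyloxy)phenyl]-3-(tert-butyldimethylsilyloxy)-7-(geranyloxy)chroman-4-ol F5 as a mixture of C4 epimers. Dess–Martin periodinane (NaHCO3, CH2Cl2) should then give (2R,3R)-2-[3,4-bis(tert-butyldimethylsilyloxy)phenyl]-3-(tert-butyldimethylsilyloxy)-7-(geranyloxy)chroman-4-one F6, and buffered fluoride (Bu4NF/AcOH, THF) removes all three silyl groups to give 13.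

**Step 5.**
- What may go wrong: pinacol boronates transmetalate to copper slowly, so protodeboronation or oxidative homocoupling of the alkenyl group may outrun C–O bond formation.
- Fallback (from 6, returning at 8): Wittig olefination of 6 with 1-(triphenylphosphoranylidene)propan-2-one (toluene, 80 °C) should give (E)-4-[3,4-bis(tert-butyldimethylsilyloxy)phenyl]but-3-en-2-one F7. Baeyer–Villiger oxidation with a buffered peracid (mCPBA, Na2HPO4, CH2Cl2, 0 °C), in which the alkenyl group migrates in preference to methyl with retention of geometry, should give 8. The oxidant must be limited to one equivalent because the product is itself an electron-rich alkene.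

**Step 2.**
- What may go wrong: acetalisation of the hydrogen-bonded, electron-rich aldehyde may stop short of completion, and the acetal may revert on isolation.
- Fallback (from 3, returning at 10): the acetal is not isolated. Aldehyde 3, trimethyl orthoformate and 8 are combined with the acid catalyst of step 6 over 5 Å MS, so that the oxocarbenium ion and 9 are generated in the presence of the alkene (a three-component variant); no new isolated compound is involved.

## Further compounds

F1 | step 6 | 3,4-bis(tert-butyldimethylsilyloxy)styrene | C=Cc1ccc(O[Si](C)(C)C(C)(C)C)c(O[Si](C)(C)C(C)(C)C)c1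
F2 | step 6 | (2S,4S)-2-[3,4-bis(tert-butyldimethylsilyloxy)phenyl]-7-{[(2E)-3,7-dimethylocta-2,6-dien-1-yl]oxy}-4-methoxychroman | CC(C)=CCC/C(C)=C/COc1ccc2c(c1)O[C@H](c1ccc(O[Si](C)(C)C(C)(C)C)c(O[Si](C)(C)C(C)(C)C)c1)C[C@@H]2OC
F3 | step 6 | (2S)-2-[3,4-bis(tert-butyldimethylsilyloxy)phenyl]-7-{[(2E)-3,7-dimethylocta-2,6-dien-1-yl]oxy}chroman-4-one | CC(C)=CCC/C(C)=C/COc1ccc2c(c1)O[C@H](c1ccc(O[Si](C)(C)C(C)(C)C)c(O[Si](C)(C)C(C)(C)C)c1)CC2=O
F4 | step 8 | (2R,3S,4R)-2-[3,4-bis(tert-butyldimethylsilyloxy)phenyl]-3-(tert-butyldimethylsilyloxy)-7-{[(2E)-3,7-dimethylocta-2,6-dien-1-yl]oxy}-4-methoxychroman | CC(C)=CCC/C(C)=C/COc1ccc2c(c1)O[C@H](c1ccc(O[Si](C)(C)C(C)(C)C)c(O[Si](C)(C)C(C)(C)C)c1)[C@@H](O[Si](C)(C)C(C)(C)C)[C@@H]2OC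
F5 | step 8 | (2R,3S)-2-[3,4-bis(tert-butyldimethylsilyloxy)phenyl]-3-(tert-butyldimethylsilyloxy)-7-{[(2E)-3,7-dimethylocta-2,6-dien-1-yl]oxy}chroman-4-ol, mixture of C4 epimers | CC(C)=CCC/C(C)=C/COc1ccc2c(c1)O[C@H](c1ccc(O[Si](C)(C)C(C)(C)C)c(O[Si](C)(C)C(C)(C)C)c1)[C@@H](O[Si](C)(C)C(C)(C)C)C2O
F6 | step 8 | (2R,3R)-2-[3,4-bis(tert-butyldimethylsilyloxy)phenyl]-3-(tert-butyldimethylsilyloxy)-7-{[(2E)-3,7-dimethylocta-2,6-dien-1-yl]oxy}chroman-4-one | CC(C)=CCC/C(C)=C/COc1ccc2c(c1)O[C@H](c1ccc(O[Si](C)(C)C(C)(C)C)c(O[Si](C)(C)C(C)(C)C)c1)[C@@H](O[Si](C)(C)C(C)(C)C)C2=O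
F7 | step 5 | (E)-4-[3,4-bis(tert-butyldimethylsilyloxy)phenyl]but-3-en-2-one | CC(=O)/C=C/c1ccc(O[Si](C)(C)C(C)(C)C)c(O[Si](C)(C)C(C)(C)C)c1
F0 | step 2 | none | none
A1 | alternative 1 | (2R,3R)-2-[3,4-bis(tert-butyldimethylsilyloxy)phenyl]-7-{[(2E)-3,7-dimethylocta-2,6-dien-1-yl]oxy}-3-hydroxy-2,3,5,6-tetrahydro-4H-chromen-4-one | CC(C)=CCC/C(C)=C/COC1CCC2=C(C=1)O[C@H](c1ccc(O[Si](C)(C)C(C)(C)C)c(O[Si](C)(C)C(C)(C)C)c1)[C@@H](O)C2=O
A2 | alternative 1 | 3-{[(2E)-3,7-dimethylocta-2,6-dien-1-yl]oxy}cyclohex-2-en-1-one | CC(C)=CCC/C(C)=C/COC1=CC(=O)CCC1
A3 | alternative 1 | methyl (2R,3S)-3-[3,4-bis(tert-butyldimethylsilyloxy)phenyl]oxirane-2-carboxylate | COC(=O)[C@@H]1O[C@H]1c1ccc(O[Si](C)(C)C(C)(C)C)c(O[Si](C)(C)C(C)(C)C)c1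
A4 | alternative 2 | (2R,3R)-2-[3,4-bis(tert-butyldimethylsilyloxy)phenyl]-3-(tert-butyldimethylsilyloxy)-7-{[(2E)-3,7-dimethylocta-2,6-dien-1-yl]oxy}chroman-4-one | CC(C)=CCC/C(C)=C/COc1ccc2c(c1)O[C@H](c1ccc(O[Si](C)(C)C(C)(C)C)c(O[Si](C)(C)C(C)(C)C)c1)[C@@H](O[Si](C)(C)C(C)(C)C)C2=O
A5 | alternative 2 | (2R,3R)-3-(2-bromo-5-{[(2E)-3,7-dimethylocta-2,6-dien-1-yl]oxy}phenoxy)-3-[3,4-bis(tert-butyldimethylsilyloxy)phenyl]-2-(tert-butyldimethylsilyloxy)-N-methoxy-N-methylpropanamide | CC(C)=CCC/C(C)=C/COc1ccc(Br)c(c1)O[C@H](c1ccc(O[Si](C)(C)C(C)(C)C)c(O[Si](C)(C)C(C)(C)C)c1)[C@@H](O[Si](C)(C)C(C)(C)C)C(=O)N(C)OC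
A6 | alternative 3 | (2R,3R)-2-[3,4-bis(tert-butyldimethylsilyloxy)phenyl]-7-{[(2E)-3,7-dimethylocta-2,6-dien-1-yl]oxy}-3-hydroxychroman-4-one | CC(C)=CCC/C(C)=C/COc1ccc2c(c1)O[C@H](c1ccc(O[Si](C)(C)C(C)(C)C)c(O[Si](C)(C)C(C)(C)C)c1)[C@@H](O)C2=O
A7 | alternative 3 | 2-{(1R)-1-[3,4-bis(tert-butyldimethylsilyloxy)phenyl]-2-oxoethoxy}-4-{[(2E)-3,7-dimethylocta-2,6-dien-1-yl]oxy}benzaldehyde (drawn as R; configurationally labile) | CC(C)=CCC/C(C)=C/COc1ccc(C=O)c(c1)O[C@H](c1ccc(O[Si](C)(C)C(C)(C)C)c(O[Si](C)(C)C(C)(C)C)c1)C=O
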